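**Retrosynthetic overview**
- Last C–C bond: Sonogashira union of two ten-carbon halves, the ethynyl-oxolane ester (fragment A) and (1Z,3Z,9E)-1-bromo-10-iododeca-1,3,9-triene (fragment B).
- Fragment A: alkyne ⇐ aldehyde ⇐ 2,5-trans-oxolanylmethanol ⇐ cobalt-catalysed aerobic oxidative cyclisation of an (R)-4-pentenol ⇐ (S)-epoxide (kinetic resolution) + acetal Grignard; the dioxolane becomes the methyl ester last.
- Fragment B: Z-selective Wittig of an (E)-7-iodoheptenyl ylide with (Z)-3-bromoacrolein; the vinyl iodide comes from hydrozirconation–iodination of hept-6-yn-1-ol, the bromoacrolein from ethyl propiolate.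
- Rings: only one ring, the oxolane, closed in step 3; C2 comes from the epoxide, C5 is set by 2,5-trans substrate control.

Assumption: the SMILES is read as methyl 4-[(2R,5S)-5-[(3E,9Z,11Z)-12-bromododeca-3,9,11-trien-1-yn-1-yl]oxolan-2-yl]butanoate (2,5-trans oxolane); in SMILES of zirconocene species each cyclopentadienyl ligand is drawn as a σ-bonded C5H5 ring.

**Fragment A**

Step 1
Reactants: 1 rac-2-(but-3-en-1-yl)oxirane
Product: 2 (2S)-2-(but-3-en-1-yl)oxirane
Conditions: (S,S)-(salen)Co(OAc) 0.5 mol% [salen = N,N′-bis(3,5-di-tert-butylsalicylidene)cyclohexane-1,2-diaminate; trivalent cobalt], H2O 0.55 equiv, neat, 0 °C → rt, 16 h; distil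
Reagents that add atoms: none
Why: Jacobsen hydrolytic kinetic resolution, in which the (S,S)-catalyst hydrolyses the (R)-epoxide much faster, so the (S)-epoxide is recovered in high ee and fixes the future C2 stereocentre of the oxolane.

Step 2
Reactants: 2 (2S)-2-(but-3-en-1-yl)oxirane; 3 2-(2-bromoethyl)-1,3-dioxolane
Product: 5 (4R)-1-(1,3-dioxolan-2-yl)oct-7-en-4-ol, via Grignard reagent 4 (not isolated)
Conditions: 3, Mg turnings, THF, 20–30 °C; then CuI 10 mol%, 2, THF, −30 → 0 °C; aq. NH4Cl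
Reagents that add atoms: none
Why: Copper-catalysed Grignard opening of a terminal epoxide occurs by SN2 at the unsubstituted CH2, so the stereocentre is untouched while the masked ester chain is attached.

Step 3
Reactants: 5 (4R)-1-(1,3-dioxolan-2-yl)oct-7-en-4-ol
Product: 6 [(2S,5R)-5-[3-(1,3-dioxolan-2-yl)propyl]oxolan-2-yl]methanol
Conditions: Co(modp)2 10 mol% [bis(1-morpholinocarbamoyl-4,4-dimethyl-1,3-pentanedionato)cobalt, Co(C12H18NO4)2; divalent cobalt], tBuOOH 10 mol%, O2 (1 atm), iPrOH, 55 °C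
Reagents that add atoms: dioxygen, O=O
Why: Mukaiyama aerobic oxidative cyclisation of a 4-pentenol closes the ring 5-exo with the side chain pseudo-equatorial, so the existing (R)-carbinol sets the new (S)-centre as the 2,5-trans isomer (typically >95:5) and O2 supplies the hydroxymethyl oxygen.

Step 4
Reactants: 6 [(2S,5R)-5-[3-(1,3-dioxolan-2-yl)propyl]oxolan-2-yl]methanol
Product: 7 (2S,5R)-5-[3-(1,3-dioxolan-2-yl)propyl]oxolane-2-carbaldehyde
Conditions: TEMPO 10 mol%, PhI(OAc)2 1.1 equiv, CH2Cl2, rt; used crude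
Reagents that add atoms: none
Why: TEMPO/PhI(OAc)2 oxoammonium oxidation stops at the aldehyde under non-basic conditions that neither epimerise the α-alkoxy centre nor cleave the dioxolane.

Step 5
Reactants: 7 (2S,5R)-5-[3-(1,3-dioxolan-2-yl)propyl]oxolane-2-carbaldehyde
Product: 8 2-{3-[(2R,5S)-5-ethynyloxolan-2-yl]propyl}-1,3-dioxolane
Conditions: dimethyl (1-diazo-2-oxopropyl)phosphonate 1.3 equiv, K2CO3 2 equiv, MeOH, 0 °C → rt
Reagents that add atoms: dimethyl (1-diazo-2-oxopropyl)phosphonate, CC(=O)C(=[N+]=[N-])P(=O)(OC)OC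
Why: Ohira–Bestmann (Seyferth–Gilbert) homologation converts the aldehyde into the terminal alkyne under mild carbonate conditions with the adjacent stereocentre retained.

Step 6
Reactants: 8 2-{3-[(2R,5S)-5-ethynyloxolan-2-yl]propyl}-1,3-dioxolane
Product: 9 4-[(2R,5S)-5-ethynyloxolan-2-yl]butanal
Conditions: 2 M aq. HCl, THF, rt
Reagents that add atoms: water, O
Why: Acid-catalysed acetal hydrolysis releases the aldehyde, and the alkyne and the oxolane ether are inert to dilute aqueous acid.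

Step 7
Reactants: 9 4-[(2R,5S)-5-ethynyloxolan-2-yl]butanal
Product: 10 methyl 4-[(2R,5S)-5-ethynyloxolan-2-yl]butanoate
Conditions: KHSO5 1.2 equiv (as Oxone, 2KHSO5·KHSO4·K2SO4), MeOH, rt, 18 h
Reagents that add atoms: methanol, CO; potassium peroxymonosulfate, [K+].[O-]S(=O)(=O)OO
Why: Oxone-mediated oxidative esterification oxidises the methyl hemiacetal through a Baeyer–Villiger-type hydride shift directly to the methyl ester without touching the terminal alkyne.

**Fragment B**

Step 8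
Reactants: 11 hept-6-yn-1-ol
Product: 13 (6E)-7-iodohept-6-en-1-ol, via alkenylzirconocene alkoxide 12 (not isolated)
Conditions: Cp2Zr(H)Cl 2.5 equiv, THF, rt, 1 h, dark; then I2 1.2 equiv, THF, 0 °C; aq. Na2S2O3
Reagents that add atoms: iodine, II
Why: Schwartz hydrozirconation adds Zr–H syn and anti-Markovnikov (one equivalent is first consumed by the OH), and stereoretentive iodinolysis then gives only the (E)-vinyl iodide.

Step 9
Reactants: 13 (6E)-7-iodohept-6-en-1-ol
Product: 14 (1E)-1,7-diiodohept-1-ene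
Conditions: I2 1.2 equiv, PPh3 1.2 equiv, imidazole 1.5 equiv, CH2Cl2, 0 °C → rt
Reagents that add atoms: iodine, II
Why: Appel-type iodination displaces the alkoxyphosphonium ion by SN2 at the primary carbon and leaves the vinyl iodide alone.

Step 10
Reactants: 14 (1E)-1,7-diiodohept-1-ene
Product: 15 [(6E)-7-iodohept-6-en-1-yl]triphenylphosphonium iodide
Conditions: PPh3 1.5 equiv, MeCN, reflux, 24 h, dark; triturate with Et2O
Reagents that add atoms: triphenylphosphine, c1ccc(cc1)P(c1ccccc1)c1ccccc1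
Why: SN2 quaternisation of PPh3 occurs only at the primary alkyl iodide, because an sp2 C–I bond does not react with a phosphine without a metal catalyst.

Step 11
Reactants: 16 ethyl prop-2-ynoate
Product: 17 ethyl (2Z)-3-bromoprop-2-enoate
Conditions: LiBr 1.2 equiv, AcOH 1.1 equiv, MeCN, 80 °C
Reagents that add atoms: lithium bromide, [Li+].[Br-]
Why: Conjugate hydrobromination of the ynoate by anti addition of bromide and a proton gives the kinetic (Z)-β-bromoacrylate.

Step 12
Reactants: 17 ethyl (2Z)-3-bromoprop-2-enoate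
Product: 18 (2Z)-3-bromoprop-2-enal
Conditions: iBu2AlH 1.05 equiv, Et2O, −78 °C, 30 min; MeOH, then aq. KNaC4H4O6 (potassium sodium tartrate); cold Et2O solution used at once, dark
Reagents that add atoms: none
Why: Partial ester reduction with iBu2AlH at −78 °C stops at the tetrahedral aluminium hemiacetal, which collapses to the aldehyde only on work-up, so the Z geometry is kept.

Step 13
Reactants: 15 [(6E)-7-iodohept-6-en-1-yl]triphenylphosphonium iodide; 18 (2Z)-3-bromoprop-2-enal
Product: 20 (1Z,3Z,9E)-1-bromo-10-iododeca-1,3,9-triene, via phosphonium ylide 19 (not isolated)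
Conditions: 15, NaN(SiMe3)2 1.0 equiv, THF, −78 °C, 30 min; then 18, −78 → 0 °C, dark
Reagents that add atoms: none
Why: Wittig olefination of a non-stabilised ylide under lithium-free conditions goes through the kinetically favoured cis-oxaphosphetane and forms the new 3Z alkene, while the (Z)-bromoalkene of the aldehyde is carried over.

**Fragment union**

Step 14
Reactants: 10 methyl 4-[(2R,5S)-5-ethynyloxolan-2-yl]butanoate; 20 (1Z,3Z,9E)-1-bromo-10-iododeca-1,3,9-triene
Product: 21 methyl 4-[(2R,5S)-5-[(3E,9Z,11Z)-12-bromododeca-3,9,11-trien-1-yn-1-yl]oxolan-2-yl]butanoate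
Conditions: Pd(PPh3)4 5 mol%, CuI 10 mol%, iPr2NH 3 equiv, THF (degassed), 20 1.2 equiv, 0 °C → rt, dark
Reagents that add atoms: none
Why: In this Sonogashira coupling zerovalent palladium inserts into the C–I bond far faster than into the dienyl C–Br bond, so the copper acetylide couples only at the vinyl iodide with retention of the E geometry and no effect on the stereocentres.

**Compound list**

1 | rac-2-(but-3-en-1-yl)oxirane | C=CCCC1CO1 | starting material
2 | (2S)-2-(but-3-en-1-yl)oxirane | C=CCC[C@H]1CO1 | intermediate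
3 | 2-(2-bromoethyl)-1,3-dioxolane | BrCCC1OCCO1 | starting material
4 | [2-(1,3-dioxolan-2-yl)ethyl]magnesium bromide | Br[Mg]CCC1OCCO1 | intermediate
5 | (4R)-1-(1,3-dioxolan-2-yl)oct-7-en-4-ol | C=CCC[C@H](O)CCCC1OCCO1 | intermediate
6 | [(2S,5R)-5-[3-(1,3-dioxolan-2-yl)propyl]oxolan-2-yl]methanol (2,5-trans) | OC[C@@H]1CC[C@@H](CCCC2OCCO2)O1 | intermediate
7 | (2S,5R)-5-[3-(1,3-dioxolan-2-yl)propyl]oxolane-2-carbaldehyde | O=C[C@@H]1CC[C@@H](CCCC2OCCO2)O1 | intermediate
8 | 2-{3-[(2R,5S)-5-ethynyloxolan-2-yl]propyl}-1,3-dioxolane | C#C[C@@H]1CC[C@@H](CCCC2OCCO2)O1 | intermediate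
9 | 4-[(2R,5S)-5-ethynyloxolan-2-yl]butanal | O=CCCC[C@@H]1CC[C@@H](C#C)O1 | intermediate
10 | methyl 4-[(2R,5S)-5-ethynyloxolan-2-yl]butanoate (fragment A) | COC(=O)CCC[C@@H]1CC[C@@H](C#C)O1 | intermediate
11 | hept-6-yn-1-ol | OCCCCCC#C | starting material
12 | bis-zirconocene species: chlorozirconocene alkoxide of (6E)-7-(chlorozirconocenyl)hept-6-en-1-ol | Cl[Zr](OCCCCC/C=C/[Zr](Cl)(C1C=CC=C1)C1C=CC=C1)(C1C=CC=C1)C1C=CC=C1 | intermediate
13 | (6E)-7-iodohept-6-en-1-ol | OCCCCC/C=C/I | intermediate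
14 | (1E)-1,7-diiodohept-1-ene | ICCCCC/C=C/I | intermediate
15 | [(6E)-7-iodohept-6-en-1-yl]triphenylphosphonium iodide | [I-].I/C=C/CCCCC[P+](c1ccccc1)(c1ccccc1)c1ccccc1 | intermediate
16 | ethyl prop-2-ynoate (ethyl propiolate) | CCOC(=O)C#C | starting material
17 | ethyl (2Z)-3-bromoprop-2-enoate | CCOC(=O)/C=C\Br | intermediate
18 | (2Z)-3-bromoprop-2-enal | O=C/C=C\Br | intermediate
19 | [(6E)-7-iodohept-6-en-1-ylidene]triphenylphosphorane | I/C=C/CCCCC=P(c1ccccc1)(c1ccccc1)c1ccccc1 | intermediate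
20 | (1Z,3Z,9E)-1-bromo-10-iododeca-1,3,9-triene (fragment B) | I/C=C/CCCC/C=C\C=C/Br | intermediate
21 | methyl 4-[(2R,5S)-5-[(3E,9Z,11Z)-12-bromododeca-3,9,11-trien-1-yn-1-yl]oxolan-2-yl]butanoate | COC(=O)CCC[C@@H]1CC[C@@H](C#C/C=C/CCCC/C=C\C=C/Br)O1 | target

**Totals**

Total step count: 14.
Longest linear sequence: 8 steps (steps 1–7, then step 14). The fragment B line is 5 steps (8, 9, 10, 13, 14) and the bromoacrolein branch 4 steps (11, 12, 13, 14).

**Three steps most likely to fail**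

Step 14. The dienyl bromide of 20 or of the product may also couple, and palladium, copper and amine can scramble the (Z,Z)-bromodiene. The fallback builds the bromodiene after the C–C coupling and sets out from 10 and 13. Sonogashira coupling of 10 with 13 (Pd(PPh3)4, CuI, iPr2NH, THF) gives methyl 4-[(2R,5S)-5-[(3E)-9-hydroxynon-3-en-1-yn-1-yl]oxolan-2-yl]butanoate F1. I2/PPh3/imidazole converts it to methyl 4-[(2R,5S)-5-[(3E)-9-iodonon-3-en-1-yn-1-yl]oxolan-2-yl]butanoate F2. PPh3 in MeCN at 60 °C gives {(6E)-9-[(2S,5R)-5-(4-methoxy-4-oxobutyl)oxolan-2-yl]non-6-en-8-yn-1-yl}triphenylphosphonium iodide F3. NaN(SiMe3)2 in THF at −78 °C forms methyl 4-[(2R,5S)-5-[(3E)-9-(triphenylphosphoranylidene)non-3-en-1-yn-1-yl]oxolan-2-yl]butanoate F4, which is condensed with 18 and comes back to the route at 21.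

Step 13. Aldehyde 18 isomerises easily to the E form and can lose HBr or undergo addition–elimination with the basic ylide, which would erode the 1Z geometry and the yield. The fallback makes the (Z)-bromoalkene last from a bromo-ylide and sets out from 13. TEMPO/PhI(OAc)2 oxidation gives (6E)-7-iodohept-6-enal F5. Still–Gennari olefination (methyl bis(2,2,2-trifluoroethoxy)phosphorylacetate, KN(SiMe3)2, 18-crown-6, THF, −78 °C) gives methyl (2Z,8E)-9-iodonona-2,8-dienoate F6. iBu2AlH (2.2 equiv, CH2Cl2, −78 °C) gives (2Z,8E)-9-iodonona-2,8-dien-1-ol F7. MnO2 in CH2Cl2 gives (2Z,8E)-9-iodonona-2,8-dienal F8. A Wittig reaction with Ph3P=CHBr (from [Ph3PCH2Br]Br and KOtBu, THF, −78 °C) then installs the (Z)-vinyl bromide and comes back to the route at 20.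

Step 5. The α-alkoxy aldehyde 7 can epimerise under K2CO3/MeOH before it is homologated, which would contaminate the trans-oxolane with the cis isomer. The fallback is a Corey–Fuchs sequence under aprotic conditions and sets out from 7. CBr4/PPh3 (CH2Cl2, 0 °C) gives 2-{3-[(2R,5S)-5-(2,2-dibromoethenyl)oxolan-2-yl]propyl}-1,3-dioxolane F9. nBuLi (2.2 equiv, THF, −78 °C) gives {[(2S,5R)-5-[3-(1,3-dioxolan-2-yl)propyl]oxolan-2-yl]ethynyl}lithium F10, which is protonated with aq. NH4Cl and comes back to the route at 8.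

**Further compounds**

F1 | step 14 | methyl 4-[(2R,5S)-5-[(3E)-9-hydroxynon-3-en-1-yn-1-yl]oxolan-2-yl]butanoate | COC(=O)CCC[C@@H]1CC[C@@H](C#C/C=C/CCCCCO)O1
F2 | step 14 | methyl 4-[(2R,5S)-5-[(3E)-9-iodonon-3-en-1-yn-1-yl]oxolan-2-yl]butanoate | COC(=O)CCC[C@@H]1CC[C@@H](C#C/C=C/CCCCCI)O1
F3 | step 14 | {(6E)-9-[(2S,5R)-5-(4-methoxy-4-oxobutyl)oxolan-2-yl]non-6-en-8-yn-1-yl}triphenylphosphonium iodide | COC(=O)CCC[C@@H]1CC[C@@H](C#C/C=C/CCCCC[P+](c2ccccc2)(c2ccccc2)c2ccccc2)O1.[I-]
F4 | step 14 | methyl 4-[(2R,5S)-5-[(3E)-9-(triphenylphosphoranylidene)non-3-en-1-yn-1-yl]oxolan-2-yl]butanoate | COC(=O)CCC[C@@H]1CC[C@@H](C#C/C=C/CCCCC=P(c2ccccc2)(c2ccccc2)c2ccccc2)O1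
F5 | step 13 | (6E)-7-iodohept-6-enal | O=CCCCC/C=C/I
F6 | step 13 | methyl (2Z,8E)-9-iodonona-2,8-dienoate | COC(=O)/C=C\CCCC/C=C/I
F7 | step 13 | (2Z,8E)-9-iodonona-2,8-dien-1-ol | OC/C=C\CCCC/C=C/I
F8 | step 13 | (2Z,8E)-9-iodonona-2,8-dienal | O=C/C=C\CCCC/C=C/I
F9 | step 5 | 2-{3-[(2R,5S)-5-(2,2-dibromoethenyl)oxolan-2-yl]propyl}-1,3-dioxolane | BrC(Br)=C[C@@H]1CC[C@@H](CCCC2OCCO2)O1
F10 | step 5 | {[(2S,5R)-5-[3-(1,3-dioxolan-2-yl)propyl]oxolan-2-yl]ethynyl}lithium | [Li]C#C[C@@H]1CC[C@@H](CCCC2OCCO2)O1
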